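**Retrosynthetic overview**

1. Actephilol C ← bis-benzyl ether 33 (hydrogenolysis) ← open keto aldehyde/aryl iodide 31 by one domino event that makes the C-3–C-4 bond of lower ring C and the aryl C-3'–O bond of the 1,4-dioxane ring (aldol addition, then copper-catalysed O-arylation, run as a dynamic kinetic asymmetric process).
2. Enabling feature: the ketal carbon C-3 of lower ring C lies between the C-2 ketone (whose other α-carbon, C-1, is quaternary) and C-4, and its aryloxy oxygen sits on C-2' of upper ring C' next to C-3'. C-3–H is therefore the only enolisable position, the aldol adduct cannot dehydrate, and the new C-4 alkoxide is held one six-membered ring away from C-3'.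
3. 31 ← upper phenol 14 + lower glyoxal aldehyde 28, joined at the mixed O,O-acetal carbon through an α-chloro ether.
4. Lower naphthalene: ring B is built from the open-chain β-keto ester 18 (naphthalene-1,3-diol 19), then C-formylation, triflate, palladium-catalysed ester arylation (quaternary C-1), chloromethyl ketone and Kornblum oxidation.
5. Upper phenanthrene: Suzuki biaryl (rings A' and C'), iodination at the future C-3' before ring B' exists, ring B' closed by Friedel–Crafts acylation and selective O-methylation of the 9-phenanthrol. Ring order: B' (upper), B (lower), then lower ring C and the dioxane ring together.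

Key step: step 19

Remarks on the chemistry (assumptions):
- Locants: the lower half is numbered as a 3,4-dihydrophenanthren-2(1H)-one (C-1 to C-10a), the upper half as a phenanthrene with primed locants; naphthalene and biphenyl intermediates carry their own usual locants.
- The sense of induction of the copper–diamine catalyst in step 19 cannot be derived from a model. The first run settles the choice of ligand enantiomer.

**Route**

Step 1
Reactants: 1 5-bromo-2-methylphenol
Product: 2 2-(benzyloxy)-4-bromo-1-methylbenzene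
Conditions: BnBr, K2CO3, DMF, rt
Reagents that add atoms: benzyl bromide, BrCc1ccccc1
Why: Williamson ether synthesis of the phenoxide with a reactive benzylic halide; no stereocenter.

Step 2
Reactants: 2 2-(benzyloxy)-4-bromo-1-methylbenzene
Product: 3 2-[3-(benzyloxy)-4-methylphenyl]-4,4,5,5-tetramethyl-1,3,2-dioxaborolane
Conditions: B2pin2, PdCl2(dppf) (3 mol %), KOAc, 1,4-dioxane, 90 °C
Reagents that add atoms: bis(pinacolato)diboron, CC1(C)OB(OC1(C)C)B1OC(C)(C)C(C)(C)O1
Why: Miyaura borylation of an unhindered aryl bromide, which tolerates the benzyl ether.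

Step 3
Reactants: 4 3-bromo-2-methylphenol
Product: 5 (3-bromo-2-methylphenoxy)(tert-butyl)dimethylsilane
Conditions: TBSCl, imidazole, DMF, rt
Reagents that add atoms: tert-butyl(chloro)dimethylsilane, CC(C)(C)[Si](C)(C)Cl
Why: Standard silylation masks the acidic phenol for the organozinc coupling, and the bulky silyl ether later shields the ortho position in the bromination.

Step 4
Reactants: 5 (3-bromo-2-methylphenoxy)(tert-butyl)dimethylsilane; 6 (2-tert-butoxy-2-oxoethyl)zinc bromide
Product: 7 tert-butyl 2-[3-(tert-butyldimethylsilyloxy)-2-methylphenyl]acetate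
Conditions: Pd2(dba)3 (1 mol %), XPhos (4 mol %), THF, 60 °C
Reagents that add atoms: none
Why: Negishi-type cross-coupling of a Reformatsky reagent (palladium-catalysed ester α-arylation under neutral conditions), which accepts the ortho methyl group and leaves the silyl ether intact.

Step 5
Reactants: 7 tert-butyl 2-[3-(tert-butyldimethylsilyloxy)-2-methylphenyl]acetate
Product: 8 tert-butyl 2-[6-bromo-3-(tert-butyldimethylsilyloxy)-2-methylphenyl]acetate
Conditions: NBS, MeCN, 0 °C → rt, dark
Reagents that add atoms: N-bromosuccinimide, O=C1CCC(=O)N1Br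
Why: Electrophilic aromatic bromination goes para to the silyloxy group (the ortho position is screened by the silyl group), which is the carbon that becomes C-4a'.

Step 6
Reactants: 8 tert-butyl 2-[6-bromo-3-(tert-butyldimethylsilyloxy)-2-methylphenyl]acetate; 3 2-[3-(benzyloxy)-4-methylphenyl]-4,4,5,5-tetramethyl-1,3,2-dioxaborolane
Product: 10 tert-butyl 2-[3'-(benzyloxy)-4-hydroxy-3,4'-dimethylbiphenyl-2-yl]acetate, via silyl ether biaryl 9 (not isolated)
Conditions: Pd(OAc)2 (3 mol %), SPhos (6 mol %), K3PO4, toluene/H2O, 80 °C; then TBAF, THF, rt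
Reagents that add atoms: none
Why: Suzuki–Miyaura coupling with a biarylphosphine ligand handles the ortho-substituted bromide, and fluoride desilylation in the same flask frees only the ring C' phenol.

Step 7
Reactants: 10 tert-butyl 2-[3'-(benzyloxy)-4-hydroxy-3,4'-dimethylbiphenyl-2-yl]acetate
Product: 11 tert-butyl 2-[3'-(benzyloxy)-4-hydroxy-5-iodo-3,4'-dimethylbiphenyl-2-yl]acetate
Conditions: NIS (1.05 equiv), cat. TFA, MeCN, 0 °C
Reagents that add atoms: N-iodosuccinimide, O=C1CCC(=O)N1I
Why: Electrophilic iodination of the free phenol at its only open ortho position (the future C-3'), much faster than attack on the benzyl ether ring; it is done before ring B' exists because a 1-methyl-2-phenanthrol would react at C-1 instead.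

Step 8
Reactants: 11 tert-butyl 2-[3'-(benzyloxy)-4-hydroxy-5-iodo-3,4'-dimethylbiphenyl-2-yl]acetate
Product: 14 6-(benzyloxy)-3-iodo-9-methoxy-1,7-dimethylphenanthren-2-ol, via biarylacetic acid 12 (not isolated), via phenanthrene-2,9-diol 13 (not isolated)
Conditions: TFA, CH2Cl2, rt, evaporate; (CF3CO)2O, CH2Cl2, 0 °C → rt; then MeOH, cat. H2SO4, 60 °C
Reagents that add atoms: methanol, CO
Why: Acidolysis of the tert-butyl ester, intramolecular Friedel–Crafts acylation through the mixed trifluoroacetic anhydride para to the benzyloxy group (closing ring B' as the 9-phenanthrol) and Fischer-type etherification of that phenanthrol through its keto tautomer, which leaves the ordinary C-2' phenol untouched.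

Step 9
Reactants: 15 (3-methoxy-4-methylphenyl)acetic acid; 16 potassium 3-ethoxy-3-oxopropanoate
Product: 18 ethyl 4-(3-methoxy-4-methylphenyl)-3-oxobutanoate, via acyl imidazolide 17 (not isolated)
Conditions: CDI, THF, rt; then 16, MgCl2, Et3N, MeCN, rt → 40 °C; 1 M HCl work-up
Reagents that add atoms: 1,1'-carbonyldiimidazole, O=C(n1ccnc1)n1ccnc1 (imidazolyl group of 17 only; no atom of it remains in 18)
Why: Masamune–Brooks C-acylation of the magnesium malonate half-ester by the acyl imidazolide, followed by decarboxylation.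

Step 10
Reactants: 18 ethyl 4-(3-methoxy-4-methylphenyl)-3-oxobutanoate
Product: 19 6-methoxy-7-methylnaphthalene-1,3-diol
Conditions: MeSO3H, 0 °C → rt
Reagents that add atoms: none
Why: Acid-mediated intramolecular Friedel–Crafts acylation by the ester carbon at the position para to the methoxy group, followed by enolisation, builds ring B from the open chain with both oxygens in place.

Step 11
Reactants: 19 6-methoxy-7-methylnaphthalene-1,3-diol
Product: 20 2,4-dihydroxy-7-methoxy-6-methylnaphthalene-1-carbaldehyde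
Conditions: POCl3, DMF, 0 °C → rt; then H2O, 50 °C
Reagents that add atoms: N,N-dimethylformamide, CN(C)C=O (formyl carbon); water, O (aldehyde oxygen)
Why: Vilsmeier–Haack formylation at the α-position that is ortho to one hydroxyl and para to the other (C-4 of the diol), the site at which naphthalene-1,3-diols react.

Step 12
Reactants: 20 2,4-dihydroxy-7-methoxy-6-methylnaphthalene-1-carbaldehyde
Product: 21 4-(benzyloxy)-2-hydroxy-7-methoxy-6-methylnaphthalene-1-carbaldehyde
Conditions: BnBr (1.05 equiv), KHCO3, DMF, 40 °C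
Reagents that add atoms: benzyl bromide, BrCc1ccccc1
Why: Williamson etherification is selective for the 4-hydroxyl because the 2-hydroxyl is tied up in a hydrogen bond to the formyl group, as in 2,4-dihydroxybenzaldehyde.

Step 13
Reactants: 21 4-(benzyloxy)-2-hydroxy-7-methoxy-6-methylnaphthalene-1-carbaldehyde
Product: 22 4-(benzyloxy)-1-formyl-7-methoxy-6-methylnaphthalen-2-yl trifluoromethanesulfonate
Conditions: Tf2O, pyridine, CH2Cl2, 0 °C
Reagents that add atoms: trifluoromethanesulfonic anhydride, O=S(=O)(OS(=O)(=O)C(F)(F)F)C(F)(F)F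
Why: O-sulfonylation of the remaining phenol turns the formylation-directing oxygen into a cross-coupling leaving group.

Step 14
Reactants: 22 4-(benzyloxy)-1-formyl-7-methoxy-6-methylnaphthalen-2-yl trifluoromethanesulfonate
Product: 23 4-(benzyloxy)-1-(dimethoxymethyl)-7-methoxy-6-methylnaphthalen-2-yl trifluoromethanesulfonate
Conditions: HC(OMe)3, MeOH, cat. TsOH, 50 °C
Reagents that add atoms: trimethyl orthoformate, COC(OC)OC
Why: Acid-catalysed acetalisation protects the aldehyde from the zinc enolate of step 15 and the carbenoid of step 16.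

Step 15
Reactants: 23 4-(benzyloxy)-1-(dimethoxymethyl)-7-methoxy-6-methylnaphthalen-2-yl trifluoromethanesulfonate; 24 [(1-methoxy-2-methylprop-1-en-1-yl)oxy]trimethylsilane
Product: 25 methyl 2-[4-(benzyloxy)-1-(dimethoxymethyl)-7-methoxy-6-methylnaphthalen-2-yl]-2-methylpropanoate
Conditions: Pd2(dba)3 (2.5 mol %), XPhos (6 mol %), ZnF2 (0.6 equiv), DMF, 80 °C
Reagents that add atoms: none
Why: Palladium-catalysed α-arylation of an ester through its silyl ketene acetal and ZnF2 (Hartwig-type coupling) creates the quaternary benzylic carbon C-1 without strong base.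

Step 16
Reactants: 25 methyl 2-[4-(benzyloxy)-1-(dimethoxymethyl)-7-methoxy-6-methylnaphthalen-2-yl]-2-methylpropanoate
Product: 26 3-[4-(benzyloxy)-1-(dimethoxymethyl)-7-methoxy-6-methylnaphthalen-2-yl]-1-chloro-3-methylbutan-2-one
Conditions: ClCH2I, MeLi·LiBr, THF/Et2O, −78 °C; then H2O at −78 °C
Reagents that add atoms: chloroiodomethane, ClCI
Why: Homologation of the ester with chloromethyllithium generated in its presence; the small carbenoid reaches the hindered ester and the tetrahedral adduct survives at −78 °C, so the chloromethyl ketone is released only on quench.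

Step 17
Reactants: 26 3-[4-(benzyloxy)-1-(dimethoxymethyl)-7-methoxy-6-methylnaphthalen-2-yl]-1-chloro-3-methylbutan-2-one
Product: 28 3-[4-(benzyloxy)-1-formyl-7-methoxy-6-methylnaphthalen-2-yl]-3-methyl-2-oxobutanal, via glyoxal dimethyl acetal 27 (not isolated)
Conditions: NaI (cat.), NaHCO3, DMSO, 80 °C; then 1 M aq HCl, THF, rt
Reagents that add atoms: dimethyl sulfoxide, CS(C)=O (oxygen of the new aldehyde); water, O (oxygen of the unmasked aryl aldehyde)
Why: Iodide-assisted Kornblum oxidation of the α-chloro ketone gives a glyoxal that has no enolisable hydrogen, and mild aqueous acid then cleaves the electron-rich aryl acetal.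

Step 18
Reactants: 28 3-[4-(benzyloxy)-1-formyl-7-methoxy-6-methylnaphthalen-2-yl]-3-methyl-2-oxobutanal; 14 6-(benzyloxy)-3-iodo-9-methoxy-1,7-dimethylphenanthren-2-ol
Product: 31 4-(benzyloxy)-2-{4-[(6-(benzyloxy)-3-iodo-9-methoxy-1,7-dimethylphenanthren-2-yl)oxy]-4-methoxy-2-methyl-3-oxobutan-2-yl}-7-methoxy-6-methylnaphthalene-1-carbaldehyde (racemic at the acetal carbon), via methyl hemiacetal 29 (not isolated), via α-chloro ether 30 (not isolated)
Conditions: MeOH, 4 Å MS, rt, evaporate; SOCl2, CH2Cl2, 0 °C → rt, evaporate; then 14, iPr2NEt, CH2Cl2, 0 °C → rt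
Reagents that add atoms: methanol, CO (methoxy group of the acetal); thionyl chloride, O=S(Cl)Cl (chlorine of 30 only)
Why: Methanol adds only to the glyoxal aldehyde, thionyl chloride turns the hemiacetal into the α-chloro ether (as in the preparation of alkyl chloro(methoxy)acetates) and the phenol displaces chloride as in MOM ether formation; the acetal carbon forms as a racemate, which is irrelevant because it is planarised in step 19.

Step 19
Reactants: 31 4-(benzyloxy)-2-{4-[(6-(benzyloxy)-3-iodo-9-methoxy-1,7-dimethylphenanthren-2-yl)oxy]-4-methoxy-2-methyl-3-oxobutan-2-yl}-7-methoxy-6-methylnaphthalene-1-carbaldehyde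
Product: 33 (3S,4S)-9,6'-di-O-benzylactephilol C, via cesium cis-aldolate 32 (not isolated)
Conditions: copper iodide CuI (10 mol %), C2-symmetric N,N'-dimethyl-1,2-diphenylethane-1,2-diamine (20 mol %, used as whichever enantiomer delivers the (3S,4S) product), Cs2CO3 (2.5 equiv), MeCN, 50 °C
Reagents that add atoms: none
Why: Proposed new method: Cs2CO3 removes the only acidic C–H of 31 (at the acetal carbon C-3, since C-1 is quaternary) and the α,α-dioxygenated cesium enolate adds to the C-4 aldehyde in a reversible 6-(enolendo)-exo-trig aldol that closes lower ring C and gives the aldolates (32 and its stereoisomers) as a pool that interconverts by retro-aldol; the closest known reaction types are the intramolecular aldol addition, the Ullmann-type intramolecular O-arylation and the copper-catalysed enantioselective desymmetrising O-arylation of diols to 1,4-benzodioxanes, merged here into one dynamic kinetic asymmetric domino. The C-4 alkoxide is then arylated at C-3' by the monovalent copper–diamine catalyst (copper alkoxide, oxidative addition of the C-3'–I bond, C–O reductive elimination from trivalent copper), an irreversible six-membered ring closure that forms the 1,4-dioxane ring. The cis relation of C-3 and C-4 is controlled by the substrate: bay strain against C-5–H forces the C-4 oxygen pseudoaxial on ring C, so only an equatorial, that is cis, C-3 aryloxy group can bring C-3' within reach, and the trans aldolates return to the pool. The absolute configuration (3S,4S) is controlled by the chiral diamine on copper, which has to select one of the two rapidly equilibrating cis enantiomers in the C–O bond-forming event. The step needs O-arylation by the aldolate and not by the enolate oxygen, which is secured because closure onto the non-enolisable aryl aldehyde is fast and the enolate is only fleeting, while C-arylation would need a four-membered ring and dehydration is impossible because C-3 carries no hydrogen after the aldol step.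

Step 20
Reactants: 33 (3S,4S)-9,6'-di-O-benzylactephilol C
Product: 34 actephilol C
Conditions: H2 (1 atm), 10 % Pd/C, EtOAc, rt
Reagents that add atoms: none
Why: Hydrogenolysis of the two unhindered primary benzyl aryl ethers under neutral conditions, which should spare the hindered cyclic secondary benzylic aryl ether at C-4 (as it does in flavans and benzodioxane neolignans) and touches neither stereocenter.

**Compound list**

1 | 5-bromo-2-methylphenol | Cc1ccc(Br)cc1O | starting material
2 | 2-(benzyloxy)-4-bromo-1-methylbenzene | Cc1ccc(Br)cc1OCc1ccccc1 | intermediate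
3 | 2-[3-(benzyloxy)-4-methylphenyl]-4,4,5,5-tetramethyl-1,3,2-dioxaborolane | Cc1ccc(B2OC(C)(C)C(C)(C)O2)cc1OCc1ccccc1 | intermediate
4 | 3-bromo-2-methylphenol | Cc1c(O)cccc1Br | starting material
5 | (3-bromo-2-methylphenoxy)(tert-butyl)dimethylsilane | Cc1c(O[Si](C)(C)C(C)(C)C)cccc1Br | intermediate
6 | (2-tert-butoxy-2-oxoethyl)zinc bromide (Reformatsky reagent, solution in THF) | CC(C)(C)OC(=O)C[Zn]Br | starting material
7 | tert-butyl 2-[3-(tert-butyldimethylsilyloxy)-2-methylphenyl]acetate | Cc1c(O[Si](C)(C)C(C)(C)C)cccc1CC(=O)OC(C)(C)C | intermediate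
8 | tert-butyl 2-[6-bromo-3-(tert-butyldimethylsilyloxy)-2-methylphenyl]acetate | Cc1c(O[Si](C)(C)C(C)(C)C)ccc(Br)c1CC(=O)OC(C)(C)C | intermediate
9 | tert-butyl 2-[3'-(benzyloxy)-4-(tert-butyldimethylsilyloxy)-3,4'-dimethylbiphenyl-2-yl]acetate | Cc1ccc(-c2ccc(O[Si](C)(C)C(C)(C)C)c(C)c2CC(=O)OC(C)(C)C)cc1OCc1ccccc1 | intermediate (not isolated)
10 | tert-butyl 2-[3'-(benzyloxy)-4-hydroxy-3,4'-dimethylbiphenyl-2-yl]acetate | Cc1ccc(-c2ccc(O)c(C)c2CC(=O)OC(C)(C)C)cc1OCc1ccccc1 | intermediate
11 | tert-butyl 2-[3'-(benzyloxy)-4-hydroxy-5-iodo-3,4'-dimethylbiphenyl-2-yl]acetate | Cc1ccc(-c2cc(I)c(O)c(C)c2CC(=O)OC(C)(C)C)cc1OCc1ccccc1 | intermediate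
12 | 2-[3'-(benzyloxy)-4-hydroxy-5-iodo-3,4'-dimethylbiphenyl-2-yl]acetic acid | Cc1ccc(-c2cc(I)c(O)c(C)c2CC(=O)O)cc1OCc1ccccc1 | intermediate (not isolated)
13 | 6-(benzyloxy)-3-iodo-1,7-dimethylphenanthrene-2,9-diol | Cc1c(O)c(I)cc2c1cc(O)c1cc(C)c(OCc3ccccc3)cc12 | intermediate (not isolated)
14 | 6-(benzyloxy)-3-iodo-9-methoxy-1,7-dimethylphenanthren-2-ol | Cc1c(O)c(I)cc2c1cc(OC)c1cc(C)c(OCc3ccccc3)cc12 | intermediate
15 | (3-methoxy-4-methylphenyl)acetic acid | COc1cc(CC(=O)O)ccc1C | starting material
16 | potassium 3-ethoxy-3-oxopropanoate | CCOC(=O)CC(=O)[O-].[K+] | starting material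
17 | 1-(1H-imidazol-1-yl)-2-(3-methoxy-4-methylphenyl)ethan-1-one | COc1cc(CC(=O)n2ccnc2)ccc1C | intermediate (not isolated)
18 | ethyl 4-(3-methoxy-4-methylphenyl)-3-oxobutanoate | CCOC(=O)CC(=O)Cc1ccc(C)c(OC)c1 | intermediate
19 | 6-methoxy-7-methylnaphthalene-1,3-diol | COc1cc2cc(O)cc(O)c2cc1C | intermediate
20 | 2,4-dihydroxy-7-methoxy-6-methylnaphthalene-1-carbaldehyde | COc1cc2c(C=O)c(O)cc(O)c2cc1C | intermediate
21 | 4-(benzyloxy)-2-hydroxy-7-methoxy-6-methylnaphthalene-1-carbaldehyde | COc1cc2c(C=O)c(O)cc(OCc3ccccc3)c2cc1C | intermediate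
22 | 4-(benzyloxy)-1-formyl-7-methoxy-6-methylnaphthalen-2-yl trifluoromethanesulfonate | COc1cc2c(C=O)c(OS(=O)(=O)C(F)(F)F)cc(OCc3ccccc3)c2cc1C | intermediate
23 | 4-(benzyloxy)-1-(dimethoxymethyl)-7-methoxy-6-methylnaphthalen-2-yl trifluoromethanesulfonate | COc1cc2c(C(OC)OC)c(OS(=O)(=O)C(F)(F)F)cc(OCc3ccccc3)c2cc1C | intermediate
24 | [(1-methoxy-2-methylprop-1-en-1-yl)oxy]trimethylsilane | COC(O[Si](C)(C)C)=C(C)C | starting material
25 | methyl 2-[4-(benzyloxy)-1-(dimethoxymethyl)-7-methoxy-6-methylnaphthalen-2-yl]-2-methylpropanoate | COc1cc2c(C(OC)OC)c(C(C)(C)C(=O)OC)cc(OCc3ccccc3)c2cc1C | intermediate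
26 | 3-[4-(benzyloxy)-1-(dimethoxymethyl)-7-methoxy-6-methylnaphthalen-2-yl]-1-chloro-3-methylbutan-2-one | COc1cc2c(C(OC)OC)c(C(C)(C)C(=O)CCl)cc(OCc3ccccc3)c2cc1C | intermediate
27 | 3-[4-(benzyloxy)-1-(dimethoxymethyl)-7-methoxy-6-methylnaphthalen-2-yl]-3-methyl-2-oxobutanal | COc1cc2c(C(OC)OC)c(C(C)(C)C(=O)C=O)cc(OCc3ccccc3)c2cc1C | intermediate (not isolated)
28 | 3-[4-(benzyloxy)-1-formyl-7-methoxy-6-methylnaphthalen-2-yl]-3-methyl-2-oxobutanal | COc1cc2c(C=O)c(C(C)(C)C(=O)C=O)cc(OCc3ccccc3)c2cc1C | intermediate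
29 | 4-(benzyloxy)-2-(4-hydroxy-4-methoxy-2-methyl-3-oxobutan-2-yl)-7-methoxy-6-methylnaphthalene-1-carbaldehyde (racemic) | COc1cc2c(C=O)c(C(C)(C)C(=O)C(O)OC)cc(OCc3ccccc3)c2cc1C | intermediate (not isolated)
30 | 4-(benzyloxy)-2-(4-chloro-4-methoxy-2-methyl-3-oxobutan-2-yl)-7-methoxy-6-methylnaphthalene-1-carbaldehyde (racemic) | COc1cc2c(C=O)c(C(C)(C)C(=O)C(Cl)OC)cc(OCc3ccccc3)c2cc1C | intermediate (not isolated)
31 | 4-(benzyloxy)-2-{4-[(6-(benzyloxy)-3-iodo-9-methoxy-1,7-dimethylphenanthren-2-yl)oxy]-4-methoxy-2-methyl-3-oxobutan-2-yl}-7-methoxy-6-methylnaphthalene-1-carbaldehyde (racemic at the acetal carbon) | COc1cc2c(C=O)c(C(C)(C)C(=O)C(OC)Oc3c(I)cc4c(cc(OC)c5cc(C)c(OCc6ccccc6)cc54)c3C)cc(OCc3ccccc3)c2cc1C | intermediate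
32 | cesium (3S,4S)-9-(benzyloxy)-3-[(6-(benzyloxy)-3-iodo-9-methoxy-1,7-dimethylphenanthren-2-yl)oxy]-3,6-dimethoxy-1,1,7-trimethyl-2-oxo-1,2,3,4-tetrahydrophenanthren-4-olate (C-4 oxygen cis to the C-3 aryloxy group) | COc1cc2c3c(cc(OCc4ccccc4)c2cc1C)C(C)(C)C(=O)[C@@](OC)(Oc1c(I)cc4c(cc(OC)c5cc(C)c(OCc6ccccc6)cc54)c1C)[C@H]3[O-].[Cs+] | intermediate (not isolated)
33 | (3S,4S)-9,6'-di-O-benzylactephilol C: (3S,4S)-9-(benzyloxy)-3,6-dimethoxy-1,1,7-trimethyl-3,4-dihydrophenanthren-2(1H)-one whose O-3 and O-4 are bonded to C-2' and C-3' of 6'-(benzyloxy)-9'-methoxy-1',7'-dimethylphenanthrene (cis-fused 1,4-dioxane) | COc1cc2c3c(cc(OCc4ccccc4)c2cc1C)C(C)(C)C(=O)[C@@]1(OC)Oc2c(cc4c(cc(OC)c5cc(C)c(OCc6ccccc6)cc54)c2C)O[C@@H]31 | intermediate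
34 | actephilol C: (3S,4S)-9-hydroxy-3,6-dimethoxy-1,1,7-trimethyl-3,4-dihydrophenanthren-2(1H)-one whose O-3 and O-4 are bonded to C-2' and C-3' of 9'-methoxy-1',7'-dimethylphenanthren-6'-ol (cis-fused 1,4-dioxane) | COc1cc2c3c(cc(O)c2cc1C)C(C)(C)C(=O)[C@@]1(OC)Oc2c(cc4c(cc(OC)c5cc(C)c(O)cc54)c2C)O[C@@H]31 | target

**Totals**

Total step count: 20.
Longest linear sequence: 12 steps (15 → 34, steps 9–20). The upper half (steps 1–8) joins at step 18.

**Steps most likely to fail**

1. Step 19 (labelled step). The copper catalyst may not discriminate well enough between the two equilibrating cis-aldolate enantiomers, so that enantiomeric purity is low, or C–O bond formation may be slower than base-induced degradation of the open keto aldehyde. The fallback sets out from 31, separates the two bond formations and introduces the chirality by separation. LiHMDS (THF, −78 °C, cold acetic acid quench) effects the intramolecular aldol addition to the racemic cis-aldol F1. A standard Ullmann ether synthesis (CuI, 1,10-phenanthroline, Cs2CO3, toluene, 90 °C) closes the dioxane ring to the racemic dibenzyl ether F2; under these conditions the aldol still equilibrates with its epimers and the bay-strain argument still selects the cis-fused ring. Preparative HPLC on an amylose tris(3,5-dimethylphenylcarbamate) phase separates F2 into 33, where the route is rejoined, and the mirror-image dibenzyl ether F3.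

2. Step 15. Transmetalation and reductive elimination at the doubly hindered centre may be slow, so that hydrolysis or reduction of the C–OTf bond wins. The fallback sets out from 23 and builds the quaternary carbon in two stages. A Negishi-type coupling with the Reformatsky reagent made from methyl bromoacetate and zinc (Pd2(dba)3, XPhos, THF, 60 °C), a primary and much less hindered nucleophile, gives the naphthylacetate F4. Exhaustive α-methylation (NaH, MeI, DMF, 0 °C → rt) passes through the monomethyl ester F5 and ends at 25.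

3. Step 18. The α-chloro ether may ionise, hydrolyse or attack C-3 of its own naphthalene before the hindered 2-iodo-6-methyl-type phenol reacts, or chlorination may be incomplete because the hemiacetal reverts to the hydrate. The fallback sets out from 26 (aldehyde still masked), bypasses step 17 and makes the aryl ether bond first. Williamson etherification of 14 with 26 (K2CO3, cat. NaI, acetone, 50 °C) gives the α-aryloxy ketone F6. Enolisation at its only acidic position (LiHMDS, THF, −78 °C) and chlorination with N-chlorosuccinimide give the α-chloro-α-aryloxy ketone F7. Silver-assisted methanolysis (AgOTf, MeOH, 2,6-di-tert-butylpyridine, CH2Cl2, −20 °C) gives the mixed acetal F8, and 1 M aq HCl in THF unmasks the aldehyde to return at 31.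

**Further compounds**

F1 | step 19 | racemic (3S*,4S*)-9-(benzyloxy)-3-[(6-(benzyloxy)-3-iodo-9-methoxy-1,7-dimethylphenanthren-2-yl)oxy]-4-hydroxy-3,6-dimethoxy-1,1,7-trimethyl-3,4-dihydrophenanthren-2(1H)-one (both enantiomers given) | COc1cc2c3c(cc(OCc4ccccc4)c2cc1C)C(C)(C)C(=O)[C@@](OC)(Oc1c(I)cc4c(cc(OC)c5cc(C)c(OCc6ccccc6)cc54)c1C)[C@H]3O.COc1cc2c3c(cc(OCc4ccccc4)c2cc1C)C(C)(C)C(=O)[C@](OC)(Oc1c(I)cc4c(cc(OC)c5cc(C)c(OCc6ccccc6)cc54)c1C)[C@@H]3O
F2 | step 19 | racemic 9,6'-di-O-benzylactephilol C (both enantiomers given) | COc1cc2c3c(cc(OCc4ccccc4)c2cc1C)C(C)(C)C(=O)[C@@]1(OC)Oc2c(cc4c(cc(OC)c5cc(C)c(OCc6ccccc6)cc54)c2C)O[C@@H]31.COc1cc2c3c(cc(OCc4ccccc4)c2cc1C)C(C)(C)C(=O)[C@]1(OC)Oc2c(cc4c(cc(OC)c5cc(C)c(OCc6ccccc6)cc54)c2C)O[C@H]31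
F3 | step 19 | (3R,4R)-9,6'-di-O-benzylactephilol C (mirror image of 33) | COc1cc2c3c(cc(OCc4ccccc4)c2cc1C)C(C)(C)C(=O)[C@]1(OC)Oc2c(cc4c(cc(OC)c5cc(C)c(OCc6ccccc6)cc54)c2C)O[C@H]31
F4 | step 15 | methyl 2-[4-(benzyloxy)-1-(dimethoxymethyl)-7-methoxy-6-methylnaphthalen-2-yl]acetate | COc1cc2c(C(OC)OC)c(CC(=O)OC)cc(OCc3ccccc3)c2cc1C
F5 | step 15 | methyl 2-[4-(benzyloxy)-1-(dimethoxymethyl)-7-methoxy-6-methylnaphthalen-2-yl]propanoate (racemic) | COc1cc2c(C(OC)OC)c(C(C)C(=O)OC)cc(OCc3ccccc3)c2cc1C
F6 | step 18 | 1-[(6-(benzyloxy)-3-iodo-9-methoxy-1,7-dimethylphenanthren-2-yl)oxy]-3-[4-(benzyloxy)-1-(dimethoxymethyl)-7-methoxy-6-methylnaphthalen-2-yl]-3-methylbutan-2-one | COc1cc2c(C(OC)OC)c(C(C)(C)C(=O)COc3c(I)cc4c(cc(OC)c5cc(C)c(OCc6ccccc6)cc54)c3C)cc(OCc3ccccc3)c2cc1C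
F7 | step 18 | 1-[(6-(benzyloxy)-3-iodo-9-methoxy-1,7-dimethylphenanthren-2-yl)oxy]-3-[4-(benzyloxy)-1-(dimethoxymethyl)-7-methoxy-6-methylnaphthalen-2-yl]-1-chloro-3-methylbutan-2-one (racemic) | COc1cc2c(C(OC)OC)c(C(C)(C)C(=O)C(Cl)Oc3c(I)cc4c(cc(OC)c5cc(C)c(OCc6ccccc6)cc54)c3C)cc(OCc3ccccc3)c2cc1C
F8 | step 18 | 1-[(6-(benzyloxy)-3-iodo-9-methoxy-1,7-dimethylphenanthren-2-yl)oxy]-3-[4-(benzyloxy)-1-(dimethoxymethyl)-7-methoxy-6-methylnaphthalen-2-yl]-1-methoxy-3-methylbutan-2-one (racemic) | COc1cc2c(C(OC)OC)c(C(C)(C)C(=O)C(OC)Oc3c(I)cc4c(cc(OC)c5cc(C)c(OCc6ccccc6)cc54)c3C)cc(OCc3ccccc3)c2cc1C
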